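**Strategy.** Everything rests on closing ring B (the tetrahydrofuran O–C3–C2–C1–C15) at C2–C3. The target offers the right handle: C3 is the β-carbon of the C4 methyl ester and carries the ring oxygen, while C2 is an unfunctionalised methylene. A primary C2 radical therefore adds 5-exo to C3 of a β-alkoxyacrylate tethered through O and the gem-dimethyl carbon C15, and the C4 radical so formed is reduced face-selectively. One operation thus forms the C2–C3 bond, ring B and the C3 and C4 stereocentres under control of C1. The precursor is an acyclic iodo β-alkoxyacrylate whose single stereocentre (C1) comes from (R)-α-terpineol; ring A is closed last by olefination at C7=C8.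

Key step: step 7

Remark: atom labels follow the cembrane numbering of the target (ring A = C1–C14, esters on C4 and C8, methyl on C12; ring B = O, C3, C2, C1, C15 with two methyls on C15); anomer mixtures (2–6) and the C8 epimers (21–24) are carried as mixtures because those centres are erased later, and compounds 1, 8, 15 and 20 are taken as catalogue chemicals.

Step 1
Reactants: 1 (R)-α-terpineol
Product: 3 (4R)-5,5-dimethyl-4-(3-oxobutyl)oxolan-2-yl acetate (anomer mixture), via keto lactol 2 (not isolated)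
Conditions: O3, CH2Cl2, −78 °C; PPh3, −78 °C → rt; then Ac2O, Et3N, DMAP (cat.), 0 °C → rt
Reagents that add atoms: ozone, O=[O+][O-]; acetic anhydride, CC(=O)OC(C)=O
Why: Ozonolysis cleaves the only alkene, the tertiary hydroxyl closes onto the new aldehyde as a five-membered lactol, and acetylation caps it as an acylal that will survive peracid; the C1 stereocentre is not involved.

Step 2
Reactants: 3 (4R)-5,5-dimethyl-4-(3-oxobutyl)oxolan-2-yl acetate
Product: 4 (4R)-4-(2-acetoxyethyl)-5,5-dimethyloxolan-2-yl acetate (anomer mixture)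
Conditions: (CF3CO)2O, H2O2·urea, Na2HPO4, CH2Cl2, 0 °C → rt
Reagents that add atoms: trifluoroperacetic acid (formed in the flask), OOC(=O)C(F)(F)F
Why: Baeyer–Villiger oxidation of the methyl ketone with buffered trifluoroperacetic acid, in which the primary alkyl group migrates in preference to methyl, turns the acetyl group into the C13 acetate.

Step 3
Reactants: 4 (4R)-4-(2-acetoxyethyl)-5,5-dimethyloxolan-2-yl acetate
Product: 5 2-[(3R)-5-hydroxy-2,2-dimethyloxolan-3-yl]ethyl acetate (lactol, anomer mixture)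
Conditions: 0.2 M HCl, THF/H2O (3:1), rt
Reagents that add atoms: water, O
Why: Selective hydrolysis of the acylal, which ionises easily to the ring oxocarbenium ion, frees the lactol, while the primary acetate is inert to dilute acid at room temperature.

Step 4
Reactants: 5 2-[(3R)-5-hydroxy-2,2-dimethyloxolan-3-yl]ethyl acetate
Product: 7 (3S)-4-(formyloxy)-3-(iodomethyl)-4-methylpentyl acetate, via anomeric hypoiodite 6 (not isolated)
Conditions: PhI(OAc)2, I2, CH2Cl2, hν (visible), rt
Reagents that add atoms: iodine, II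
Why: Suárez alkoxy-radical fragmentation, in which β-scission of the anomeric alkoxy radical leaves the ether oxygen as a formate (its carbon is the future C3) and the primary C2 radical is capped by iodine; C1 is untouched.

Step 5
Reactants: 8 methyl 2-bromopent-4-enoate (racemic)
Product: 10 methyl 2-(triphenyl-λ5-phosphanylidene)pent-4-enoate, via phosphonium bromide 9 (not isolated)
Conditions: PPh3, toluene, 90 °C; then 1 M NaOH, CH2Cl2, 0 °C
Reagents that add atoms: triphenylphosphine, c1ccc(cc1)P(c1ccccc1)c1ccccc1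
Why: SN2 quaternisation of PPh3 by the α-bromo ester and deprotonation of the salt is the standard preparation of an ester-stabilised Wittig ylide.

Step 6
Reactants: 7 (3S)-4-(formyloxy)-3-(iodomethyl)-4-methylpentyl acetate; 10 methyl 2-(triphenyl-λ5-phosphanylidene)pent-4-enoate
Product: 11 methyl (2E)-2-[({(3S)-5-acetoxy-3-(iodomethyl)-2-methylpentan-2-yl}oxy)methylidene]pent-4-enoate (the iodo β-alkoxyacrylate)
Conditions: 10 (3 equiv), toluene, 100 °C, sealed tube
Reagents that add atoms: none
Why: Wittig olefination of a formate ester works because the formyl carbonyl is aldehyde-like whereas the acetate is not attacked, the fully substituted ylide carbon cannot be C-formylated, and the neopentyl-type iodide is too hindered to alkylate the ylide; the E enol ether is expected, and either geometry gives the same radical in step 7.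

Step 7
Reactants: 11 methyl (2E)-2-[({(3S)-5-acetoxy-3-(iodomethyl)-2-methylpentan-2-yl}oxy)methylidene]pent-4-enoate
Product: 12 methyl (2S)-2-[(2S,4R)-4-(2-acetoxyethyl)-5,5-dimethyloxolan-2-yl]pent-4-enoate
Conditions: Bu3SnH (1.5 equiv), Et3B (0.3 equiv), air, toluene (0.01 M), −78 °C; KF (aq) work-up
Reagents that add atoms: none
Why: Bu3Sn• (from Bu3SnH, Et3B and air) abstracts iodine, the primary C2 radical adds to C3 of the β-alkoxyacrylate, and the tertiary α-ester radical at C4 is reduced by Bu3SnH, which carries the chain. The closest known reaction type is the 5-exo cyclisation of alkyl radicals onto β-alkoxyacrylates, α-alkyl-substituted ones included, followed by low-temperature hydrogen transfer to an α-ester radical flanked by a cyclic ether. Ring B closes in the 5-exo-trig mode, helped by the gem-dimethyl group at C15 and by the polarity match between a nucleophilic radical and an electron-poor alkene. C3 is set by a chair-like transition state with the s-trans enol ether and the C1 side chain pseudo-equatorial, which places the C1 and C3 substituents trans on the ring. C4 is set by the exocyclic effect: with C3–H eclipsing the ester to minimise allylic strain, the stannane attacks the face anti to ring carbon C2 and gives the 3,4-anti (3S,4S) isomer. The step needs cyclisation to outrun direct reduction of the C2 radical, which high dilution and the fast closure secure, and it needs both facial selectivities, for which −78 °C is chosen.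

Step 8
Reactants: 12 methyl (2S)-2-[(2S,4R)-4-(2-acetoxyethyl)-5,5-dimethyloxolan-2-yl]pent-4-enoate
Product: 13 methyl (2S)-2-[(2S,4R)-4-(2-hydroxyethyl)-5,5-dimethyloxolan-2-yl]pent-4-enoate
Conditions: AcCl (0.3 equiv), MeOH, 0 °C → rt
Reagents that add atoms: none
Why: Acid-catalysed transesterification (HCl from AcCl in MeOH) removes the acetate without base, so the epimerisable C4 centre of the β-alkoxy ester is never enolised, and the methyl ester can only exchange with methanol.

Step 9
Reactants: 13 methyl (2S)-2-[(2S,4R)-4-(2-hydroxyethyl)-5,5-dimethyloxolan-2-yl]pent-4-enoate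
Product: 14 methyl (2S)-2-[(2S,4S)-4-(2-iodoethyl)-5,5-dimethyloxolan-2-yl]pent-4-enoate (same spatial arrangement; the descriptor changes with the iodine)
Conditions: I2, PPh3, imidazole, CH2Cl2, 0 °C → rt
Reagents that add atoms: iodine, II
Why: Appel-type iodination converts the unhindered primary alcohol into the C13 iodide by SN2 displacement of the alkoxyphosphonium ion, and the esters, ether and alkene are inert.

Step 10
Reactants: 15 3-[(tert-butyldimethylsilyl)oxy]propanal
Product: 16 tert-butyl{[(3Z)-4-iodopent-3-en-1-yl]oxy}dimethylsilane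
Conditions: EtPPh3I, n-BuLi, THF, 0 °C; I2, −78 °C; NaN(SiMe3)2, −20 °C; then 15, −78 → −20 °C
Reagents that add atoms: ethyltriphenylphosphonium iodide, CC[P+](c1ccccc1)(c1ccccc1)c1ccccc1.[I-]; iodine, II
Why: Stork–Zhao olefination, in which the α-iodo ylide made in the flask reacts with the aldehyde under kinetic control to give the (Z)-2-iodo-2-alkene, fixes the future C11=C12 geometry (iodine cis to C10).

Step 11
Reactants: 16 tert-butyl{[(3Z)-4-iodopent-3-en-1-yl]oxy}dimethylsilane
Product: 17 (2Z)-5-bromo-2-iodopent-2-ene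
Conditions: Ph3PBr2, CH2Cl2, 0 °C → rt
Reagents that add atoms: dibromotriphenylphosphorane, BrP(Br)(c1ccccc1)(c1ccccc1)c1ccccc1
Why: Ph3PBr2 converts a primary silyl ether directly into the bromide (silyl transfer to bromide, then SN2 on the alkoxyphosphonium ion) and leaves the vinyl iodide untouched.

Step 12
Reactants: 14 methyl (2S)-2-[(2S,4S)-4-(2-iodoethyl)-5,5-dimethyloxolan-2-yl]pent-4-enoate; 17 (2Z)-5-bromo-2-iodopent-2-ene
Product: 19 methyl (2S)-2-{(2S,4R)-4-[(3Z)-6-bromo-3-methylhex-3-en-1-yl]-5,5-dimethyloxolan-2-yl}pent-4-enoate, via alkylzinc iodide 18 (not isolated)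
Conditions: Zn dust (activated with BrCH2CH2Br, Me3SiCl), THF, 40 °C; then 17 (1.3 equiv), Pd(PPh3)4 (5 mol%), THF, rt
Reagents that add atoms: none
Why: Negishi coupling forms C12–C13 with retention of the Z geometry, because zinc inserts into the primary C–I bond in the presence of the ester and the zerovalent palladium catalyst reacts with the vinyl iodide but not with the primary bromide.

Step 13
Reactants: 19 methyl (2S)-2-{(2S,4R)-4-[(3Z)-6-bromo-3-methylhex-3-en-1-yl]-5,5-dimethyloxolan-2-yl}pent-4-enoate; 20 trimethyl phosphonoacetate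
Product: 21 methyl (2S)-2-{(2S,4R)-4-[(3Z)-7-(dimethoxyphosphoryl)-8-methoxy-3-methyl-8-oxooct-3-en-1-yl]-5,5-dimethyloxolan-2-yl}pent-4-enoate (both C8 epimers)
Conditions: 20 (3 equiv), NaH (2.5 equiv), THF/DMF, 0 °C; then 19, NaI (cat.), 50 °C
Reagents that add atoms: none
Why: SN2 alkylation of sodium trimethyl phosphonoacetate by the primary bromide forms C8–C9, excess nucleophile limits dialkylation, and this stabilised anion is too weak a base to enolise the C4 ester.

Step 14
Reactants: 21 methyl (2S)-2-{(2S,4R)-4-[(3Z)-7-(dimethoxyphosphoryl)-8-methoxy-3-methyl-8-oxooct-3-en-1-yl]-5,5-dimethyloxolan-2-yl}pent-4-enoate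
Product: 23 methyl (2S)-2-{(2S,4R)-4-[(3Z)-7-(dimethoxyphosphoryl)-8-methoxy-3-methyl-8-oxooct-3-en-1-yl]-5,5-dimethyloxolan-2-yl}-5-hydroxypentanoate, via alkylborane 22 (not isolated)
Conditions: 9-BBN, THF, 0 °C → rt; then NaOAc (aq), 30% H2O2, 0 °C → rt
Reagents that add atoms: hydrogen peroxide, OO
Why: Hydroboration–oxidation with 9-BBN adds anti-Markovnikov to the monosubstituted alkene only, and the buffered oxidation avoids strong base, so the δ-hydroxy ester can be taken on at once before it lactonises.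

Step 15
Reactants: 23 methyl (2S)-2-{(2S,4R)-4-[(3Z)-7-(dimethoxyphosphoryl)-8-methoxy-3-methyl-8-oxooct-3-en-1-yl]-5,5-dimethyloxolan-2-yl}-5-hydroxypentanoate
Product: 24 methyl (2S)-2-{(2S,4R)-4-[(3Z)-7-(dimethoxyphosphoryl)-8-methoxy-3-methyl-8-oxooct-3-en-1-yl]-5,5-dimethyloxolan-2-yl}-5-oxopentanoate
Conditions: Dess–Martin periodinane, NaHCO3, CH2Cl2, 0 °C → rt
Reagents that add atoms: none
Why: Dess–Martin oxidation gives the C7 aldehyde under buffered neutral conditions that touch neither the phosphonate, the trisubstituted alkene nor C4.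

Step 16
Reactants: 24 methyl (2S)-2-{(2S,4R)-4-[(3Z)-7-(dimethoxyphosphoryl)-8-methoxy-3-methyl-8-oxooct-3-en-1-yl]-5,5-dimethyloxolan-2-yl}-5-oxopentanoate
Product: 25 dimethyl (1R,4Z,8E,12S,13S)-4,15,15-trimethyl-14-oxabicyclo[11.2.1]hexadeca-4,8-diene-8,12-dicarboxylate (CNP0164914.1)
Conditions: LiCl, DBU, MeCN, rt, slow addition (final 1 mM)
Reagents that add atoms: none
Why: Intramolecular Horner–Wadsworth–Emmons olefination under Masamune–Roush conditions at high dilution closes the 14-membered ring A at C7=C8, reversible addition and elimination through the less crowded oxaphosphetane give the E enoate (ester trans to C6), and the mild base leaves C4 and ring B intact.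

**Compound list**

1 | (R)-α-terpineol, 2-[(1R)-4-methylcyclohex-3-en-1-yl]propan-2-ol | CC1=CC[C@@H](CC1)C(C)(C)O | starting material
2 | keto lactol, 4-[(3R)-5-hydroxy-2,2-dimethyloxolan-3-yl]butan-2-one (anomers) | OC1C[C@@H](CCC(C)=O)C(C)(C)O1 | intermediate
3 | (4R)-5,5-dimethyl-4-(3-oxobutyl)oxolan-2-yl acetate (anomers) | CC(=O)OC1C[C@@H](CCC(C)=O)C(C)(C)O1 | intermediate
4 | (4R)-4-(2-acetoxyethyl)-5,5-dimethyloxolan-2-yl acetate (anomers) | CC(=O)OC1C[C@@H](CCOC(C)=O)C(C)(C)O1 | intermediate
5 | 2-[(3R)-5-hydroxy-2,2-dimethyloxolan-3-yl]ethyl acetate (anomers) | OC1C[C@@H](CCOC(C)=O)C(C)(C)O1 | intermediate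
6 | anomeric hypoiodite, 2-[(3R)-5-(iodooxy)-2,2-dimethyloxolan-3-yl]ethyl acetate | IOC1C[C@@H](CCOC(C)=O)C(C)(C)O1 | intermediate
7 | (3S)-4-(formyloxy)-3-(iodomethyl)-4-methylpentyl acetate | IC[C@@H](CCOC(C)=O)C(C)(C)OC=O | intermediate
8 | methyl 2-bromopent-4-enoate (racemic) | COC(=O)C(Br)CC=C | starting material
9 | (1-methoxy-1-oxopent-4-en-2-yl)triphenylphosphonium bromide | COC(=O)C(CC=C)[P+](c1ccccc1)(c1ccccc1)c1ccccc1.[Br-] | intermediate
10 | methyl 2-(triphenyl-λ5-phosphanylidene)pent-4-enoate | COC(=O)C(CC=C)=P(c1ccccc1)(c1ccccc1)c1ccccc1 | intermediate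
11 | methyl (2E)-2-[({(3S)-5-acetoxy-3-(iodomethyl)-2-methylpentan-2-yl}oxy)methylidene]pent-4-enoate | IC[C@@H](CCOC(C)=O)C(C)(C)O/C=C(\CC=C)C(=O)OC | intermediate
12 | methyl (2S)-2-[(2S,4R)-4-(2-acetoxyethyl)-5,5-dimethyloxolan-2-yl]pent-4-enoate | C=CC[C@H](C(=O)OC)[C@@H]1C[C@@H](CCOC(C)=O)C(C)(C)O1 | intermediate
13 | methyl (2S)-2-[(2S,4R)-4-(2-hydroxyethyl)-5,5-dimethyloxolan-2-yl]pent-4-enoate | C=CC[C@H](C(=O)OC)[C@@H]1C[C@@H](CCO)C(C)(C)O1 | intermediate
14 | methyl (2S)-2-[(2S,4S)-4-(2-iodoethyl)-5,5-dimethyloxolan-2-yl]pent-4-enoate | C=CC[C@H](C(=O)OC)[C@@H]1C[C@@H](CCI)C(C)(C)O1 | intermediate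
15 | 3-[(tert-butyldimethylsilyl)oxy]propanal | O=CCCO[Si](C)(C)C(C)(C)C | starting material
16 | tert-butyl{[(3Z)-4-iodopent-3-en-1-yl]oxy}dimethylsilane | C/C(I)=C/CCO[Si](C)(C)C(C)(C)C | intermediate
17 | (2Z)-5-bromo-2-iodopent-2-ene | C/C(I)=C/CCBr | intermediate
18 | alkylzinc iodide from 14, {2-[(3S,5S)-5-[(2S)-1-methoxy-1-oxopent-4-en-2-yl]-2,2-dimethyloxolan-3-yl]ethyl}zinc iodide | C=CC[C@H](C(=O)OC)[C@@H]1C[C@@H](CC[Zn]I)C(C)(C)O1 | intermediate
19 | methyl (2S)-2-{(2S,4R)-4-[(3Z)-6-bromo-3-methylhex-3-en-1-yl]-5,5-dimethyloxolan-2-yl}pent-4-enoate | C=CC[C@H](C(=O)OC)[C@@H]1C[C@@H](CC/C(C)=C\CCBr)C(C)(C)O1 | intermediate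
20 | trimethyl phosphonoacetate | COC(=O)CP(=O)(OC)OC | starting material
21 | methyl (2S)-2-{(2S,4R)-4-[(3Z)-7-(dimethoxyphosphoryl)-8-methoxy-3-methyl-8-oxooct-3-en-1-yl]-5,5-dimethyloxolan-2-yl}pent-4-enoate (C8 epimers) | C=CC[C@H](C(=O)OC)[C@@H]1C[C@@H](CC/C(C)=C\CCC(C(=O)OC)P(=O)(OC)OC)C(C)(C)O1 | intermediate
22 | alkylborane, methyl (2S)-5-(9-borabicyclo[3.3.1]nonan-9-yl)-2-{(2S,4R)-4-[(3Z)-7-(dimethoxyphosphoryl)-8-methoxy-3-methyl-8-oxooct-3-en-1-yl]-5,5-dimethyloxolan-2-yl}pentanoate | B1(C2CCCC1CCC2)CCC[C@H](C(=O)OC)[C@@H]1C[C@@H](CC/C(C)=C\CCC(C(=O)OC)P(=O)(OC)OC)C(C)(C)O1 | intermediate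
23 | methyl (2S)-2-{(2S,4R)-4-[(3Z)-7-(dimethoxyphosphoryl)-8-methoxy-3-methyl-8-oxooct-3-en-1-yl]-5,5-dimethyloxolan-2-yl}-5-hydroxypentanoate | OCCC[C@H](C(=O)OC)[C@@H]1C[C@@H](CC/C(C)=C\CCC(C(=O)OC)P(=O)(OC)OC)C(C)(C)O1 | intermediate
24 | methyl (2S)-2-{(2S,4R)-4-[(3Z)-7-(dimethoxyphosphoryl)-8-methoxy-3-methyl-8-oxooct-3-en-1-yl]-5,5-dimethyloxolan-2-yl}-5-oxopentanoate | O=CCC[C@H](C(=O)OC)[C@@H]1C[C@@H](CC/C(C)=C\CCC(C(=O)OC)P(=O)(OC)OC)C(C)(C)O1 | intermediate
25 | dimethyl (1R,4Z,8E,12S,13S)-4,15,15-trimethyl-14-oxabicyclo[11.2.1]hexadeca-4,8-diene-8,12-dicarboxylate | COC(=O)/C1=C/CC[C@H](C(=O)OC)[C@@H]2C[C@@H](CC/C(C)=C\CC1)C(C)(C)O2 | target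

**Step count.** Total: 16 steps. Longest linear sequence: 13 steps (1–4, 6–9, 12–16) from 1; the ylide (step 5) and the vinyl iodide (steps 10–11) are made in parallel.

**Steps most likely to fail**

Step 7. What may go wrong: erosion of facial selectivity in the ring closure (C1/C3 cis isomer) or in the hydrogen transfer at C4, or reduction of the C2 radical before it cyclises. Fallback, from 4 back to 12: the tetrahydrofuran already present in 4 is kept and the C3–C4 bond is made by an ionic route instead. The oxocarbenium ion of 4 (Me3SiOTf, CH2Cl2, −78 °C) is captured at C3 by the ketene silyl acetal F1, made from methyl pent-4-enoate with LiN(iPr)2 and Me3SiCl. Attack on the envelope face that keeps the C1 side chain pseudo-equatorial is expected to give the 2,4-trans ring. C4 is not controlled in this variant, so the C4 epimers would be separated by chromatography before the route is rejoined at 12.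

Step 6. What may go wrong: slow addition of the hindered ylide to the formate, loss of the formyl group, or slow alkylation of the ylide by the iodide on prolonged heating. Fallback, from 7 back to 11: the enol ether is built from the free tertiary alcohol and the allyl group is added last. Selective methanolysis of the formate (KHCO3, MeOH, 0 °C; the acetate reacts far more slowly) gives the tertiary alcohol F2. PMe3-catalysed conjugate addition to methyl propiolate (CH2Cl2, rt) gives the (E)-β-alkoxyacrylate F3. α-Iodination (N-iodosuccinimide, AcOH cat., then Et3N) gives the (Z)-α-iodo acrylate F4. Stille coupling with allyltributylstannane (Pd2(dba)3, AsPh3, CuI, DMF, rt), which leaves the hindered alkyl iodide alone, returns 11.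

Step 16. What may go wrong: intermolecular olefination (oligomers) competing with ring closure, and incomplete control of the C7=C8 geometry in the ring-forming event. Fallback, from 14 directly to 25: the enoate is made intermolecularly, where its geometry can be checked and purified, and ring A is closed at C12–C13 instead. Hydroboration of 14 with 9-BBN gives the alkylborane F5, which buffered H2O2 (NaOAc) oxidises to the iodo alcohol F6. Dess–Martin oxidation gives the iodo aldehyde F7. Horner–Wadsworth–Emmons reaction (NaH, THF, 0 °C) with the iodoalkenyl phosphonate F8, made from 17 and 20 (NaH, DMF), gives the seco diiodide F9 with the E enoate. Zinc inserts selectively into the alkyl C–I bond to give the alkylzinc iodide F10, which is added slowly to Pd(PPh3)4 in THF (intramolecular Negishi coupling at high dilution) to give 25.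

**Further compounds**

F1 | step 7 | [(1-methoxypenta-1,4-dien-1-yl)oxy]trimethylsilane | COC(=CCC=C)O[Si](C)(C)C
F2 | step 6 | (3S)-4-hydroxy-3-(iodomethyl)-4-methylpentyl acetate | IC[C@@H](CCOC(C)=O)C(C)(C)O
F3 | step 6 | methyl (2E)-3-{[(3S)-5-acetoxy-3-(iodomethyl)-2-methylpentan-2-yl]oxy}prop-2-enoate | IC[C@@H](CCOC(C)=O)C(C)(C)O/C=C/C(=O)OC
F4 | step 6 | methyl (2Z)-3-{[(3S)-5-acetoxy-3-(iodomethyl)-2-methylpentan-2-yl]oxy}-2-iodoprop-2-enoate | IC[C@@H](CCOC(C)=O)C(C)(C)O/C=C(\I)C(=O)OC
F5 | step 16 | methyl (2S)-5-(9-borabicyclo[3.3.1]nonan-9-yl)-2-[(2S,4S)-4-(2-iodoethyl)-5,5-dimethyloxolan-2-yl]pentanoate | B1(C2CCCC1CCC2)CCC[C@H](C(=O)OC)[C@@H]1C[C@@H](CCI)C(C)(C)O1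
F6 | step 16 | methyl (2S)-5-hydroxy-2-[(2S,4S)-4-(2-iodoethyl)-5,5-dimethyloxolan-2-yl]pentanoate | OCCC[C@H](C(=O)OC)[C@@H]1C[C@@H](CCI)C(C)(C)O1
F7 | step 16 | methyl (2S)-2-[(2S,4S)-4-(2-iodoethyl)-5,5-dimethyloxolan-2-yl]-5-oxopentanoate | O=CCC[C@H](C(=O)OC)[C@@H]1C[C@@H](CCI)C(C)(C)O1
F8 | step 16 | methyl (5Z)-2-(dimethoxyphosphoryl)-6-iodohept-5-enoate | C/C(I)=C/CCC(C(=O)OC)P(=O)(OC)OC
F9 | step 16 | dimethyl (2E,6S)-2-[(3Z)-4-iodopent-3-en-1-yl]-6-[(2S,4S)-4-(2-iodoethyl)-5,5-dimethyloxolan-2-yl]hept-2-enedioate | COC(=O)/C(CC/C=C(I)/C)=C/CC[C@H](C(=O)OC)[C@@H]1C[C@@H](CCI)C(C)(C)O1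
F10 | step 16 | alkylzinc iodide of F9 (zinc on the former iodoethyl carbon) | COC(=O)/C(CC/C=C(I)/C)=C/CC[C@H](C(=O)OC)[C@@H]1C[C@@H](CC[Zn]I)C(C)(C)O1
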